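The numbers are made up; the result is computed.

In a one-step world the open intermediate would just be whatever had been made, so when you asked me for a quick number and guessed that it drains away to nothing, I began from the scheme.

    starting material + coupling partner → open intermediate + by-product (k1 = 0.27 M⁻¹ s⁻¹)
    open intermediate ⇌ target (K2 = 14, k2 = 0.028 s⁻¹)
    open intermediate ⇌ isomer of the product (K3 = 2.7, k3 = 0.012 s⁻¹)
    coupling partner + target → over-reaction product (k4 = 0.016 M⁻¹ s⁻¹)
    open intermediate + capture agent → trapped intermediate (k5 = 0.27 M⁻¹ s⁻¹)

the same everywhere: starting material 0.30 M; capture agent 0.0150 M
- alder: coupling partner 1.20 equiv; a single well-mixed tank run continuously and read at steady state, 400 s in it on average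
- cedar: coupling partner 1.20 equiv (fed, over 64.0 s); a stirred flask in which coupling partner is dosed at a steady rate over 64.0 s without added volume, worked up at 80 s; time 80 s
- ash: coupling partner 1.20 equiv; a closed flask charged with all of it at once and left for 80 s; time 80 s
- birch: coupling partner 1.20 equiv; one stirred flow tank at steady state, fed with the mixture as stated, mean residence time 80 s

- the stated concentrations are those of everything mixed, before any reaction; amounts are the same in each set-up
- the feed brings no volume worth counting
- run time (cedar): 80 s

* order of the set-ups by the amount of open intermediate at the outlet or at the end, in percent of the starting material put in, highest first (alder / cedar / ash / birch)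
* amount of open intermediate at the outlet or at the end, in percent of the starting material put in, alder
* amount of open intermediate at the outlet or at the end, in percent of the starting material put in, cedar
* amount of open intermediate at the outlet or at the end, in percent of the starting material put in, ash
* amount of open intermediate at the outlet or at the end, in percent of the starting material put in, birch

I doubted your hunch, since steps 2 and 3 run back. When I divided each back rate by its forward rate, time dropped out: at balance, target stands at K2 times the open intermediate and isomer at K3 times. At full balance the open intermediate therefore keeps e = 1/(1 + K2 + K3) = 5.65 %, the balance share, of whatever sits in those three forms.

Steps 2 and 3 share the open intermediate, so the approach to that balance has two rates, which add up to the sum of the forward and back constants, 0.0464 s⁻¹. Solving the two steps together gave a fast rate λ1 = 0.0428 s⁻¹ and a slow rate λ2 = 0.00368 s⁻¹, with half times of 16.2 s and 188 s. I left capture out of both rates, as its half-life of 170 s as charged in ash is longer than the 25 s of the forward step 2.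

For ash I treated the making as first order at kf = 0.0972 s⁻¹, with the coupling partner as charged. Adding the balance share to a remainder that decays at λ1, with the slow rate's part left out, gave 11.2 % at the end. I took that as low, since the making slows as starting material, the limiting reagent, and coupling partner both fall.

I put alder lowest because its 400 s on average is longer than both half times. I put cedar first because it is worked up 16.0 s after its last dose, about the fast half time, with birch second.

The forecast gave cedar > birch > ash > alder, with alder 8.4 %, cedar 23 %, ash 13 % and birch 19 %, on the ground that “whatever was made in the last 25 s or so dominates what is left”.

The simulation gave cedar > birch > ash > alder, with alder 8.40 %, cedar 23.2 %, ash 12.9 % and birch 19.1 %.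

Ash stood 1.7 percentage points above my figure, and alder stood at 1.49 times the balance share. The slow half time of 188 s is longer than the 120 s half-life of target by step 4 alone, as charged in ash. Cedar, left ten times as long, held 4.44 % of its starting material as open intermediate after 800 s, which is 0.786 of the balance share.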